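The 2,3-dihydrobenzofuran ring (O1–C2–C3–C3a–C7a) is disconnected at O1–C7a and C2–C3, a formal [3+2] union of the C=O group of O-silyl vanillin with ring A. The feature exploited is the 1,3-relationship of benzylic C3 and aromatic C7a across C3a. With the hydroxymethyl carbon on C3 at the acyl level (chiral imide), C3 is a nucleophile; with C7a as an aryl triflate, it is an electrophile. In one flask, an Evans syn-aldol forms C2–C3 and both stereocentres, then palladium-catalysed O-arylation closes the ring. The precursor is an ortho-triflyloxy arylacetyl oxazolidinone that already carries the protected feruloyl ester.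

Key step: step 8

Assumption: read from the SMILES, the target is the trans-(2R,3S)-2,3-dihydrobenzofuran, and the route is planned for this enantiomer.

Step 1
Reactants: 1 dihydroconiferyl alcohol [4-(3-hydroxypropyl)-2-methoxyphenol]
Product: 2 2-bromo-4-(3-hydroxypropyl)-6-methoxyphenol
Conditions: NBS (1.0 equiv), i-Pr2NH (cat.), CH2Cl2, 0 °C
Reagents that add atoms: N-bromosuccinimide (NBS), O=C1CCC(=O)N1Br
Why: Electrophilic aromatic bromination is directed by the free phenol to its only open ortho position (the para position carries the propyl chain), which places bromine on the carbon that becomes C3a.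

Step 2
Reactants: 2 2-bromo-4-(3-hydroxypropyl)-6-methoxyphenol
Product: 3 2-bromo-4-(3-hydroxypropyl)-6-methoxyphenyl trifluoromethanesulfonate
Conditions: PhNTf2, Et3N, DMAP (cat.), CH2Cl2, rt
Reagents that add atoms: N-phenylbis(trifluoromethanesulfonimide), O=S(=O)(N(c1ccccc1)S(=O)(=O)C(F)(F)F)C(F)(F)F
Why: The triflimide sulfonylates the acidic phenoxide and leaves the primary alcohol untouched (chemoselective O-triflation), which turns the phenolic carbon into the future electrophilic C7a.

Step 3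
Reactants: 4 (E)-ferulic acid
Product: 6 (E)-4-O-TBS-ferulic acid [(E)-3-[4-(tert-butyldimethylsilyloxy)-3-methoxyphenyl]acrylic acid], via bis-silylated ferulate 5 (not isolated)
Conditions: TBSCl (2.2 equiv), imidazole, DMF, rt; then AcOH/THF/H2O, rt
Reagents that add atoms: tert-butyldimethylsilyl chloride (TBSCl), CC(C)(C)[Si](C)(C)Cl
Why: Silylation of both acidic sites followed by selective hydrolysis of the labile silyl ester leaves the phenol as its TBS ether (silyl ether protection).

Step 4
Reactants: 3 2-bromo-4-(3-hydroxypropyl)-6-methoxyphenyl trifluoromethanesulfonate, 6 (E)-4-O-TBS-ferulic acid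
Product: 7 3-[3-bromo-5-methoxy-4-(trifluoromethylsulfonyloxy)phenyl]propyl (E)-4-O-TBS-ferulate
Conditions: DIC, DMAP (cat.), CH2Cl2, 0 °C to rt
Reagents that add atoms: none
Why: Steglich-type carbodiimide/DMAP esterification joins the primary alcohol to the acid, and aryl bromide, aryl triflate and aryl silyl ether are inert to it.

Step 5
Reactants: 8 (R)-4-benzyloxazolidin-2-one, 9 bromoacetyl bromide
Product: 11 (R)-4-benzyl-3-(bromoacetyl)oxazolidin-2-one, via lithium oxazolidinide 10 (not isolated)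
Conditions: n-BuLi, THF, −78 °C; then 9, −78 °C
Reagents that add atoms: none
Why: N-Acylation of the lithiated oxazolidinone occurs at the acid bromide carbonyl, which is far more electrophilic than the alkyl bromide at low temperature.

Step 6
Reactants: 7 3-[3-bromo-5-methoxy-4-(trifluoromethylsulfonyloxy)phenyl]propyl (E)-4-O-TBS-ferulate, 11 (R)-4-benzyl-3-(bromoacetyl)oxazolidin-2-one
Product: 13 3-{3-[2-((R)-4-benzyl-2-oxooxazolidin-3-yl)-2-oxoethyl]-5-methoxy-4-(trifluoromethylsulfonyloxy)phenyl}propyl (E)-4-O-TBS-ferulate, via Reformatsky reagent 12 (not isolated)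
Conditions: 11, Zn dust (TMSCl-activated), THF, rt; then 7, Pd(dba)2 (cat.), P(t-Bu)3 (cat.), THF, 50 °C
Reagents that add atoms: none
Why: Zinc insertion gives the imide zinc enolate, which undergoes palladium-catalysed α-arylation (Reformatsky–Negishi coupling) because monophosphine-ligated zerovalent palladium inserts into C–Br in preference to C–OTf and the neutral zinc enolate spares the cinnamate ester and the imide.

Step 7
Reactants: 14 vanillin
Product: 15 4-O-TBS-vanillin [4-(tert-butyldimethylsilyloxy)-3-methoxybenzaldehyde]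
Conditions: TBSCl, imidazole, CH2Cl2, rt
Reagents that add atoms: tert-butyldimethylsilyl chloride (TBSCl), CC(C)(C)[Si](C)(C)Cl
Why: Silyl ether formation masks the phenol so that the aldehyde tolerates the boron enolate and the basic coupling stage.

Step 8
Reactants: 13 3-{3-[2-((R)-4-benzyl-2-oxooxazolidin-3-yl)-2-oxoethyl]-5-methoxy-4-(trifluoromethylsulfonyloxy)phenyl}propyl (E)-4-O-TBS-ferulate, 15 4-O-TBS-vanillin
Product: 19 (R)-4-benzyl-3-{[(2R,3R)-2-(4-TBSO-3-methoxyphenyl)-7-methoxy-5-[3-((E)-4-O-TBS-feruloyloxy)propyl]-2,3-dihydrobenzofuran-3-yl]carbonyl}oxazolidin-2-one, via boron enolate 16 (not isolated), via boron aldolate 17 (not isolated), via syn-aldol 18 (not isolated)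
Conditions: Bu2BOTf, i-Pr2NEt, CH2Cl2, −78 to 0 °C; 15, −78 to 0 °C; MeOH, then evaporation; same flask: toluene, K3PO4, Pd2(dba)3 (cat.), t-BuXPhos (cat.), 60 °C
Reagents that add atoms: none
Why: Soft enolisation of 13 gives the (Z)-boron enolate, which adds to the aldehyde through a closed Zimmerman–Traxler chair (Evans syn-aldol) to form C2–C3; methanolysis frees the alcohol, whose oxygen is then joined to C7a by palladium-catalysed intramolecular C–O coupling of the aryl triflate, so that the aldehyde C=O and the C3/C7a pair of ring A combine in a formal [3+2] annulation. The closest known reaction types are the boron aldol of arylacetyl imides and the Buchwald–Hartwig-type cyclisation of 2-(2-halophenyl)ethanols to dihydrobenzofurans, here telescoped in one flask. The five-membered ring O1–C2–C3–C3a–C7a closes by C(sp2)–O reductive elimination from a six-membered aryl(alkoxo)palladium chelate formed after oxidative addition into C7a–OTf. C3 and C2 are both set by the (R)-4-benzyl auxiliary, whose dipole-minimised enolate exposes one face and gives the (2R,3R)-syn aldol; the coupling touches neither centre, so syn becomes the trans-2,3 ring. The step needs ring closure to outrun retro-aldol, β-hydride elimination and triflyl transfer, which the weak heterogeneous base (low free alkoxide concentration), the bulky biarylphosphine (fast reductive elimination) and the five-ring geometry are chosen to secure. C3, the only epimerisable centre, already sits in the thermodynamically preferred trans arrangement, and any C2 epimer is a separable diastereomer because the auxiliary is still attached.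

Step 9
Reactants: 19 (R)-4-benzyl-3-{[(2R,3R)-2-(4-TBSO-3-methoxyphenyl)-7-methoxy-5-[3-((E)-4-O-TBS-feruloyloxy)propyl]-2,3-dihydrobenzofuran-3-yl]carbonyl}oxazolidin-2-one
Product: 20 3-[(2R,3S)-2-(4-TBSO-3-methoxyphenyl)-3-(hydroxymethyl)-7-methoxy-2,3-dihydrobenzofuran-5-yl]propyl (E)-4-O-TBS-ferulate
Conditions: NaBH4, THF/H2O, 0 °C to rt
Reagents that add atoms: none
Why: Borohydride reduces the activated exocyclic imide carbonyl to the primary alcohol (reductive cleavage of an Evans auxiliary) while the conjugated alkyl ester is untouched; neither stereocentre is involved, and C3 becomes (S) only through the change in CIP priorities.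

Step 10
Reactants: 21 (E)-p-coumaric acid
Product: 23 (E)-4-O-TBS-p-coumaric acid [(E)-3-[4-(tert-butyldimethylsilyloxy)phenyl]acrylic acid], via bis-silylated coumarate 22 (not isolated)
Conditions: TBSCl (2.2 equiv), imidazole, DMF, rt; then AcOH/THF/H2O, rt
Reagents that add atoms: tert-butyldimethylsilyl chloride (TBSCl), CC(C)(C)[Si](C)(C)Cl
Why: Double silylation followed by selective hydrolysis of the silyl ester gives the phenol-protected acid (silyl ether protection).

Step 11
Reactants: 20 3-[(2R,3S)-2-(4-TBSO-3-methoxyphenyl)-3-(hydroxymethyl)-7-methoxy-2,3-dihydrobenzofuran-5-yl]propyl (E)-4-O-TBS-ferulate, 23 (E)-4-O-TBS-p-coumaric acid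
Product: 24 tris-O-TBS-boehmenan X [(2R,3S)-diester with all three phenols as TBS ethers]
Conditions: DIC, DMAP (cat.), CH2Cl2, 0 °C to rt
Reagents that add atoms: none
Why: Carbodiimide/DMAP acylation (Steglich esterification) uses the alcohol as the nucleophile, so the C3–CH2–O carbon is never turned into a leaving group and elimination towards the benzofuran is avoided.

Step 12
Reactants: 24 tris-O-TBS-boehmenan X
Product: 25 (+)-boehmenan X
Conditions: TBAF, AcOH, THF, 0 °C
Reagents that add atoms: none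
Why: Fluoride cleaves the three aryl silyl ethers (desilylation), and the acetic acid buffer keeps the phenols protonated so that the cinnamate esters and the base-sensitive 2-(4-hydroxyaryl)dihydrobenzofuran (quinone-methide ring opening) are preserved.

Compound list
1 | dihydroconiferyl alcohol, 4-(3-hydroxypropyl)-2-methoxyphenol | COc1cc(CCCO)ccc1O | starting material
2 | 2-bromo-4-(3-hydroxypropyl)-6-methoxyphenol | COc1cc(CCCO)cc(Br)c1O | intermediate
3 | 2-bromo-4-(3-hydroxypropyl)-6-methoxyphenyl trifluoromethanesulfonate | COc1cc(CCCO)cc(Br)c1OS(=O)(=O)C(F)(F)F | intermediate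
4 | (E)-ferulic acid | COc1cc(/C=C/C(=O)O)ccc1O | starting material
5 | tert-butyldimethylsilyl (E)-3-[4-(tert-butyldimethylsilyloxy)-3-methoxyphenyl]acrylate (bis-silylated ferulate) | COc1cc(/C=C/C(=O)O[Si](C)(C)C(C)(C)C)ccc1O[Si](C)(C)C(C)(C)C | intermediate
6 | (E)-4-O-TBS-ferulic acid | COc1cc(/C=C/C(=O)O)ccc1O[Si](C)(C)C(C)(C)C | intermediate
7 | 3-[3-bromo-5-methoxy-4-(trifluoromethylsulfonyloxy)phenyl]propyl (E)-4-O-TBS-ferulate | COc1cc(/C=C/C(=O)OCCCc2cc(OC)c(OS(=O)(=O)C(F)(F)F)c(Br)c2)ccc1O[Si](C)(C)C(C)(C)C | intermediate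
8 | (R)-4-benzyloxazolidin-2-one | O=C1N[C@H](Cc2ccccc2)CO1 | starting material
9 | bromoacetyl bromide | BrCC(Br)=O | starting material
10 | lithium (R)-4-benzyl-2-oxooxazolidin-3-ide | [Li+].O=C1[N-][C@H](Cc2ccccc2)CO1 | intermediate
11 | (R)-4-benzyl-3-(bromoacetyl)oxazolidin-2-one | O=C(CBr)N1[C@H](Cc2ccccc2)COC1=O | intermediate
12 | bromozinc enolate (Reformatsky reagent) of 11 | Br[Zn]CC(=O)N1[C@H](Cc2ccccc2)COC1=O | intermediate
13 | 3-{3-[2-((R)-4-benzyl-2-oxooxazolidin-3-yl)-2-oxoethyl]-5-methoxy-4-(trifluoromethylsulfonyloxy)phenyl}propyl (E)-4-O-TBS-ferulate | COc1cc(/C=C/C(=O)OCCCc2cc(OC)c(OS(=O)(=O)C(F)(F)F)c(CC(=O)N3[C@H](Cc4ccccc4)COC3=O)c2)ccc1O[Si](C)(C)C(C)(C)C | intermediate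
14 | vanillin | COc1cc(C=O)ccc1O | starting material
15 | 4-O-TBS-vanillin | COc1cc(C=O)ccc1O[Si](C)(C)C(C)(C)C | intermediate
16 | (Z)-dibutylboron enolate of 13 | COc1cc(/C=C/C(=O)OCCCc2cc(OC)c(OS(=O)(=O)C(F)(F)F)c(/C=C(\OB(CCCC)CCCC)N3[C@H](Cc4ccccc4)COC3=O)c2)ccc1O[Si](C)(C)C(C)(C)C | intermediate
17 | dibutylboron aldolate of the (2R,3R)-syn-aldol | COc1cc(/C=C/C(=O)OCCCc2cc(OC)c(OS(=O)(=O)C(F)(F)F)c(c2)[C@@H](C(=O)N2[C@H](Cc3ccccc3)COC2=O)[C@@H](OB(CCCC)CCCC)c2ccc(O[Si](C)(C)C(C)(C)C)c(OC)c2)ccc1O[Si](C)(C)C(C)(C)C | intermediate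
18 | (R)-4-benzyl-3-[(2R,3R)-3-hydroxy-3-(4-TBSO-3-methoxyphenyl)-2-{3-methoxy-2-(trifluoromethylsulfonyloxy)-5-[3-((E)-4-O-TBS-feruloyloxy)propyl]phenyl}propanoyl]oxazolidin-2-one (syn-aldol) | COc1cc(/C=C/C(=O)OCCCc2cc(OC)c(OS(=O)(=O)C(F)(F)F)c(c2)[C@@H](C(=O)N2[C@H](Cc3ccccc3)COC2=O)[C@@H](O)c2ccc(O[Si](C)(C)C(C)(C)C)c(OC)c2)ccc1O[Si](C)(C)C(C)(C)C | intermediate
19 | (R)-4-benzyl-3-{[(2R,3R)-2-(4-TBSO-3-methoxyphenyl)-7-methoxy-5-[3-((E)-4-O-TBS-feruloyloxy)propyl]-2,3-dihydrobenzofuran-3-yl]carbonyl}oxazolidin-2-one | COc1cc(/C=C/C(=O)OCCCc2cc(OC)c3c(c2)[C@@H](C(=O)N2[C@H](Cc4ccccc4)COC2=O)[C@H](c2ccc(O[Si](C)(C)C(C)(C)C)c(OC)c2)O3)ccc1O[Si](C)(C)C(C)(C)C | intermediate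
20 | 3-[(2R,3S)-2-(4-TBSO-3-methoxyphenyl)-3-(hydroxymethyl)-7-methoxy-2,3-dihydrobenzofuran-5-yl]propyl (E)-4-O-TBS-ferulate | COc1cc(/C=C/C(=O)OCCCc2cc(OC)c3c(c2)[C@@H](CO)[C@H](c2ccc(O[Si](C)(C)C(C)(C)C)c(OC)c2)O3)ccc1O[Si](C)(C)C(C)(C)C | intermediate
21 | (E)-p-coumaric acid | OC(=O)/C=C/c1ccc(O)cc1 | starting material
22 | tert-butyldimethylsilyl (E)-3-[4-(tert-butyldimethylsilyloxy)phenyl]acrylate (bis-silylated coumarate) | CC(C)(C)[Si](C)(C)OC(=O)/C=C/c1ccc(O[Si](C)(C)C(C)(C)C)cc1 | intermediate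
23 | (E)-4-O-TBS-p-coumaric acid | OC(=O)/C=C/c1ccc(O[Si](C)(C)C(C)(C)C)cc1 | intermediate
24 | tris-O-TBS-boehmenan X, (2R,3S) | COc1cc(/C=C/C(=O)OCCCc2cc(OC)c3c(c2)[C@@H](COC(=O)/C=C/c2ccc(O[Si](C)(C)C(C)(C)C)cc2)[C@H](c2ccc(O[Si](C)(C)C(C)(C)C)c(OC)c2)O3)ccc1O[Si](C)(C)C(C)(C)C | intermediate
25 | (+)-boehmenan X, (2R,3S) | COc1cc(/C=C/C(=O)OCCCc2cc(OC)c3c(c2)[C@@H](COC(=O)/C=C/c2ccc(O)cc2)[C@H](c2ccc(O)c(OC)c2)O3)ccc1O | target

Total step count: 12. Longest linear sequence: 8 steps (steps 1, 2, 4, 6, 8, 9, 11, 12).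

Steps most likely to fail

Step 8. The aldolate may fragment by retro-aldol reaction before the C–O bond closes, with erosion of C2 through reversible aldolisation; β-hydride elimination at palladium or transfer of the triflyl group to the alkoxide could also compete. The fallback sets out from 13 and postpones ring closure until the carbonyl group that allows fragmentation and epimerisation is gone. The same boron aldol is run with a buffered oxidative work-up and the syn-aldol 18 is isolated. Reduction with NaBH4 in THF/H2O gives the (1R,2S)-1,3-diol F1. Its primary hydroxyl is masked selectively with TrCl/pyridine/DMAP to give the trityl ether F2. Palladium-catalysed O-arylation of the remaining secondary benzylic alcohol then gives the trityl-protected dihydrobenzofuran F3. Removal of the trityl group with aqueous acetic acid comes back to the route at 20.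

Step 6. The imide zinc enolate may self-condense or be protonated faster than it transmetalates, so that the aryl bromide is recovered or reduced. The fallback sets out from 7 and attaches the auxiliary by acylation instead of carrying it through the cross-coupling. Coupling of 7 with the commercial Reformatsky reagent of tert-butyl bromoacetate under the same catalyst should give the tert-butyl arylacetate F4. Cleavage with CF3CO2H in CH2Cl2 gives the arylacetic acid F5. Activation as the pivalic mixed anhydride (PivCl, Et3N) and acylation of lithium oxazolidinide 10 comes back to the route at 13.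

Step 9. Hydride may attack the endocyclic carbamate carbonyl (ring-opened hydroxy amide), the ferulate ester may be partly reduced or hydrolysed, or the basic medium may open the dihydrofuran by E1cB elimination. The fallback sets out from 19 and separates cleavage from reduction. Hydrolysis with LiOH/H2O2 in THF/H2O at 0 °C gives the carboxylic acid F6. Chemoselective reduction of the acid through its isobutyl mixed carbonic anhydride with NaBH4 comes back to the route at 20.

Further compounds
F1 | step 8 | 3-{3-[(1R,2S)-1,3-dihydroxy-1-(4-TBSO-3-methoxyphenyl)propan-2-yl]-5-methoxy-4-(trifluoromethylsulfonyloxy)phenyl}propyl (E)-4-O-TBS-ferulate (diol) | COc1cc(/C=C/C(=O)OCCCc2cc(OC)c(OS(=O)(=O)C(F)(F)F)c(c2)[C@@H](CO)[C@@H](O)c2ccc(O[Si](C)(C)C(C)(C)C)c(OC)c2)ccc1O[Si](C)(C)C(C)(C)C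
F2 | step 8 | primary trityl ether of F1 | COc1cc(/C=C/C(=O)OCCCc2cc(OC)c(OS(=O)(=O)C(F)(F)F)c(c2)[C@@H](COC(c2ccccc2)(c2ccccc2)c2ccccc2)[C@@H](O)c2ccc(O[Si](C)(C)C(C)(C)C)c(OC)c2)ccc1O[Si](C)(C)C(C)(C)C
F3 | step 8 | trityl ether of 20, (2R,3S) | COc1cc(/C=C/C(=O)OCCCc2cc(OC)c3c(c2)[C@@H](COC(c2ccccc2)(c2ccccc2)c2ccccc2)[C@H](c2ccc(O[Si](C)(C)C(C)(C)C)c(OC)c2)O3)ccc1O[Si](C)(C)C(C)(C)C
F4 | step 6 | 3-[3-(2-tert-butoxy-2-oxoethyl)-5-methoxy-4-(trifluoromethylsulfonyloxy)phenyl]propyl (E)-4-O-TBS-ferulate | COc1cc(/C=C/C(=O)OCCCc2cc(OC)c(OS(=O)(=O)C(F)(F)F)c(CC(=O)OC(C)(C)C)c2)ccc1O[Si](C)(C)C(C)(C)C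
F5 | step 6 | 2-{3-methoxy-2-(trifluoromethylsulfonyloxy)-5-[3-((E)-4-O-TBS-feruloyloxy)propyl]phenyl}acetic acid | COc1cc(/C=C/C(=O)OCCCc2cc(OC)c(OS(=O)(=O)C(F)(F)F)c(CC(=O)O)c2)ccc1O[Si](C)(C)C(C)(C)C
F6 | step 9 | (2R,3R)-2-(4-TBSO-3-methoxyphenyl)-7-methoxy-5-[3-((E)-4-O-TBS-feruloyloxy)propyl]-2,3-dihydrobenzofuran-3-carboxylic acid | COc1cc(/C=C/C(=O)OCCCc2cc(OC)c3c(c2)[C@@H](C(=O)O)[C@H](c2ccc(O[Si](C)(C)C(C)(C)C)c(OC)c2)O3)ccc1O[Si](C)(C)C(C)(C)C
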